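## Structural features

- **Skeleton and labels.** The target is a daucane-type diester on a bicyclo[5.3.0]decene. Cyclopentane ring A (C4–C5–C6–C7–C8) is fused through the C4–C8 bond to cycloheptene ring B (C1=C2–C3–C4–C8–C9–C10). The labels follow the ring atoms in the order of the SMILES, and C1 is the methyl-bearing olefinic carbon.
- **Configuration.** Read literally, the SMILES places the C4 methyl group, H8 and O7 on one face (β), which means a cis ring fusion. The isopropyl group, O3 (isovalerate) and O9 (4-hydroxybenzoate) lie on the other face (α); the descriptors are 3S,4R,7S,8S,9R.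
- **Stereocentre array.** The five stereocentres are contiguous: C3–C4–C8–C9 form a row and C7 branches from C8. C4 is quaternary and C7 is a fully substituted carbinol, so three neighbouring carbons of ring A carry their larger carbon substituent (C3, C9, isopropyl) on the same face.
- **Fragile groups.** These are the neopentyl allylic C3 ester (ionisation, allylic shift), the tertiary O7–H that is β to C9 (retro-aldol or dehydration whenever C9 is a ketone), H8 at that same stage (epimerisation towards the trans-fused series), the free phenol, and two different esters on two similar secondary oxygens.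
- **Real difficulty.** Ring B must be made together with quaternary C4 and a crowded all-cis array that equilibration would not favour. The two halves of the nearly symmetric ring B (C2/C10, C3/C9) must also be told apart.
- **Feature exploited by the key step.** The oxygenated carbons C3 and C9 flank the fusion bond, so C3–C4–C8–C9 is a 1,4-dioxygenated chain, the retron of a cleaved cyclobutane-1,2-diol. Tying C3 to C9 folds ring B into a four-membered ring and a five-membered ring C (C3–C2–C1–C10–C9), and the resulting 5-4-5 tricycle is the [2+2] adduct of two simple cyclopentenes.

## Logic of the disconnections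

**21 ⇒ 20 ⇒ 18 + 19.** The cuts are the two O–Si bonds (phenol, O7) and the acyl bond O3–C(=O). The ionisable allylic ester and the free phenol are the most fragile groups, so they are made last. The target shrinks to one allylic alcohol. The forward steps must acylate a neopentyl allylic alcohol without ionising it and desilylate under buffered conditions.

**18 ⇒ 17 ⇒ 15.** The cuts are C3–H and the C1=C2 π bond. A C3 ketone can enolise only towards C2 because C4 is quaternary, so the olefin position follows from the constitution. One stereocentre and the olefin disappear. The forward steps need dehydrogenation in the presence of an aryl ester and hydride delivery to the β face of C3.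

**15 ⇒ 11 + 14, and 14 ⇒ 12.** The cuts are the acyl bond O9–C(=O) and one O–Si bond. While C3 is still a ketone, O9–H is the only acylable hydroxyl. The two secondary oxygens are therefore differentiated by timing, without extra protecting groups. The tertiary O7–H must stay inert.

**11 ⇒ 10.** The cut is C9–H. O7–H is β to C9 and to no other carbonyl, so a hydroxyl-bound hydride breaks the pseudo-symmetry of the dione and fixes C9. One more stereocentre goes. The forward step needs intramolecular delivery that is faster than epimerisation at C8.

**10 ⇒ 9 ⇒ 8.** Here the C3–C9 bond is reconnected; in the forward direction it is cleaved. A 1,4-dione across the fusion bond is the product of a glycol scission. The seven-membered ring is exchanged for a four- and a five-membered ring, no medium-ring closure is needed, and the cis fusion is locked by strain. The C7 carbinol must be in place before the scission, because a C7 ketone would make H8 doubly activated.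

**8 ⇒ 7 ⇒ 6 ⇒ 4.** The cuts are C7–O and C7–C(isopropyl). O7 must stand on the convex face, where a carbon nucleophile would also attack a ketone. The carbon is therefore attached to sp2 C7 first and the oxygen arrives last. This leads back to a plain ketone. The forward steps need enolisation towards C6 only, and radical capture faster than ring opening.

**4 ⇒ 2 + 3 (key).** The cuts are C3–C4 and C8–C9.
- In one sentence: an enantioselective [2+2] photocycloaddition of 3 to 2 builds a 5-4-5 tricycle whose central C3–C9 bond is later cut to release ring B.
- One operation makes the quaternary C4, the cis C4/C8 pair, both links between ring A and the future ring B, and places both oxygens.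
- A tricycle with five stereocentres falls back to two achiral cyclopentenes.
- Only enantiofacial control is required.

**2 ⇒ 1.** The cut is C3–C9, formed by reductive ester coupling. It leads to a commercial diester that already carries the C1 methyl group.

## Other disconnections considered

**Alternative 1:** Cut C1=C2 by ring-closing metathesis, the cut that comes to mind first.
- Forward key step: the second-generation Grubbs catalyst would close the diene triol A1 to the bicyclic triol A2.
- The cut removes no stereocentre. A1 still holds all five, and C3 and C9 become exocyclic carbinols that must be set by additions to aldehydes on a crowded cyclopentane, one of them next to quaternary C4.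
- At the C9 aldehyde stage H8 is enolisable on a ring whose three large groups must share one face, so equilibration would drain it to the trans isomer.
- The metathesis would have to join a 1,1-disubstituted olefin to a vinyl group on a neopentyl carbinol, and A2 leaves two similar secondary alcohols to differentiate.
- The chosen plan makes C3–C4 and C8–C9 in one step, takes the cis array from ring strain instead of equilibrium, and differentiates O3 from O9 by timing.

**Alternative 2:** Cut the same bonds C3–C4 and C8–C9 thermally on a ring that lacks C1, then insert C1.
- Forward key step: an endo Diels–Alder reaction of 3 with the (E,E)-diene A3 would give hydrindenone A4 and set C3, C4, C8 and C9 in the right relative sense in one event.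
- A C–CH3 unit would then be inserted into C2=C10 by halocarbene cyclopropanation, electrocyclic opening and hydride capture.
- In the ground state the β-methyl group raises the LUMO of the enone and shields C4. A diene rich enough to react is unlikely to tolerate the strong Lewis acids that would be needed.
- The insertion runs through a 2-methylallyl cation whose termini C2 and C10 differ only by remote groups, so the olefin position is not dictated.
- Only the cyclopropane epimer with the halide over the ring can open disrotatorily to a cis-cycloheptenyl cation.
- The photochemical version pays no penalty for β-substitution and needs no insertion.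

**Alternative 3:** Buy C7 and cut C4–C8 as an aldol condensation.
- Forward key step: ozonolysis of (R)-terpinen-4-ol A5 and intramolecular aldol condensation would give enal A6, which holds ten skeletal carbons with C7 correct.
- A C3 nucleophile would then be added to C4 and ring B closed.
- With C7 fixed first, every later carbon–carbon bond must form cis to the isopropyl group. Conjugate addition should come anti to it and give the wrong C4.
- The formyl-bearing C8 should relax to the trans arrangement, and no step would set more than one centre.
- The chosen plan installs C7 last, from the convex face, where the steric bias works for the target.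

Key step: step 2

Assumption 1: the SMILES is taken literally, so the C4 methyl group and H8 are cis (cis-fused hydroazulene).
Assumption 2: in step 2 the catalyst antipode is the one that leaves open the enone face leading to 4 as drawn; both antipodes derive from commercial proline derivatives.
Assumption 3: compounds 4 to 16 are drawn as the expected major diastereomer (cis-anti-cis, C1 methyl α). Isomers that differ only at C1, C3 or C9 are carried along and converge at 10 and 17.

## Steps

Step 1
Reactants: 1 dimethyl 3-methylpentanedioate
Product: 2 4-methyl-1,2-bis(trimethylsilyloxy)cyclopent-1-ene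
Conditions: Na (4.4 equiv), Me3SiCl (4.5 equiv), toluene, reflux
Reagents that add atoms: chlorotrimethylsilane, C[Si](C)(C)Cl
Why: Acyloin condensation with chlorosilane trapping (Rühlmann modification): the two ester carbonyl carbons are joined reductively (C3–C9) and the enediolate is silylated before Dieckmann-type side reactions can start; closure of a five-membered ring is the most favourable case. No stereocentre arises because 2 has a mirror plane through C1.

Step 2
Reactants: 2 4-methyl-1,2-bis(trimethylsilyloxy)cyclopent-1-ene; 3 3-methylcyclopent-2-en-1-one
Product: 4 cis-anti-cis 6,9-dimethyl-1,7-bis(trimethylsilyloxy)tricyclo[5.3.0.0(2,6)]decan-3-one (C7 ketone; C4 methyl and H8 β; O3 O9 and C1 methyl α)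
Conditions: 2 (5 equiv), AlBr3-activated diarylprolinol-derived B-aryl oxazaborolidine (50 mol %), CH2Cl2, −75 °C, hν (366 nm)
Reagents that add atoms: none
Why: Binding of the carbonyl oxygen of 3 to the boron Lewis acid shifts its π–π* band to longer wavelength, so that 366 nm light excites mainly the bound enone, which after intersystem crossing adds to the electron-rich C3=C9 bond of 2 through a triplet 1,4-biradical that collapses to the cyclobutane (enone–alkene [2+2] photocycloaddition). The closest known reaction types are the uncatalysed photocycloaddition of cyclic enones to 1,2-bis(silyloxy)cycloalkenes and the oxazaborolidine–AlBr3-catalysed enantioselective intermolecular [2+2] photocycloaddition of cyclic enones, β-alkyl ones included; the same Lewis acid class promotes thermal [2+2] reactions of silyl enol ethers at −78 °C, which shows that such ethers survive it. One ring is closed, the four-membered ring C3–C4–C8–C9, by intermolecular formation of C3–C4 and C8–C9 ending in 1,4-biradical recombination, and with it the periphery C3–C2–C1–C10–C9–C8–C4 becomes the latent ring B. C4 and C8 must come out cis because a trans-fused bicyclo[3.2.0]heptanone from a five-membered enone is too strained, and their absolute sense is fixed by the aryl groups of the catalyst, which shield one face of the bound enone. C3 and C9 are cis by the constraint of ring C and anti to ring A for steric reasons, and the C1 methyl group should prefer the face away from the incoming enone; these three centres are erased in steps 6 and 10, so their control is not needed. No regiochemical question arises because 2 is constitutionally symmetric, and β-substitution is no handicap in the excited state, so quaternary C4 can be made next to fully substituted C3. The only selectivity the step needs is enantiofacial, and it is secured by selective excitation of the chiral complex at low temperature.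

Step 3
Reactants: 4 tricyclic ketone
Product: 6 6,9-dimethyl-1,7-bis(trimethylsilyloxy)tricyclo[5.3.0.0(2,6)]dec-3-en-3-yl trifluoromethanesulfonate (C6=C7 enol triflate), via potassium enolate 5 (not isolated)
Conditions: KHMDS, THF, −78 °C; then PhNTf2, −78 to 0 °C
Reagents that add atoms: N-phenylbis(trifluoromethanesulfonimide), O=S(=O)(N(c1ccccc1)S(=O)(=O)C(F)(F)F)C(F)(F)F
Why: Kinetic deprotonation can only go to C6, since an enolate towards C8 would put a double bond at the cyclobutane ring fusion, and O-sulfonylation of the enolate is standard enol triflate synthesis. Removal of the carbonyl group at once also disarms the β-silyloxy ketone C7/C9, which could otherwise open by retro-aldol cleavage of C8–C9.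

Step 4
Reactants: 6 enol triflate
Product: 7 3-isopropyl-6,9-dimethyl-1,7-bis(trimethylsilyloxy)tricyclo[5.3.0.0(2,6)]dec-3-ene (C6=C7 olefin with isopropyl on C7)
Conditions: iPrZnBr (2 equiv), PdCl2(dppf) (5 mol %), THF, 50 °C
Reagents that add atoms: isopropylzinc bromide, CC(C)[Zn]Br
Why: Negishi coupling of an alkenyl triflate with a secondary alkylzinc halide; the wide bite angle of dppf favours reductive elimination over β-hydride elimination, so that the branched group should be transferred unchanged. The silyl ethers are inert and no stereocentre is involved.

Step 5
Reactants: 7 isopropyl olefin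
Product: 8 3-isopropyl-6,9-dimethyl-1,7-bis(trimethylsilyloxy)tricyclo[5.3.0.0(2,6)]decan-3-ol (O7–H exo = β; isopropyl endo = α)
Conditions: Mn(dpm)3 (10 mol %), PhSiH3, O2 (1 atm), iPrOH, 0 °C
Reagents that add atoms: dioxygen, O=O
Why: Mukaiyama hydration by metal-hydride hydrogen atom transfer: H adds to C6, the tertiary C7 radical is captured by O2 and the peroxy species is reduced to the alcohol (Markovnikov). The concave face of ring A is covered by the cyclobutane and the C9 silyloxy group, so O2 should arrive on the convex β face next to H8, which sets C7 with O7 β and isopropyl α, the epimer that addition of an isopropyl nucleophile to 4 could not give. Saturation with O2 at low temperature keeps capture ahead of cyclobutylcarbinyl ring opening.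

Step 6
Reactants: 8 tricyclic tertiary alcohol
Product: 10 cis-fused 3-hydroxy-3-isopropyl-6,8a-dimethyloctahydroazulene-4,8-dione (C3 and C9 ketones; O7–H β; H8 β), via triol 9 (not isolated)
Conditions: K2CO3 (cat.), MeOH, 0 °C; evaporation; then Pb(OAc)4, CH2Cl2, −20 to 0 °C
Reagents that add atoms: none
Why: Methanolysis frees the cis-1,2-diol and Criegee glycol cleavage cuts C3–C9 with release of cyclobutane strain, so that the four-membered ring and ring C merge into ring B with carbonyl groups exactly at C3 and C9. C4, C7 and C8 are untouched, hence the cis fusion of step 2 is carried over, and all photoadduct diastereomers that differ at C3 and C9 converge. The weakly acidic medium protects the β-hydroxy ketone from retro-aldol cleavage and H8 from epimerisation.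

Step 7
Reactants: 10 hydroxy dione
Product: 11 cis-fused 3,4-dihydroxy-3-isopropyl-6,8a-dimethyloctahydroazulen-8-one (C3 ketone; O7–H β; O9–H α)
Conditions: Me4NBH(OAc)3, MeCN–AcOH, −30 °C
Reagents that add atoms: none
Why: Evans–Saksena reduction: O7–H replaces an acetate on boron and hydride is delivered within the complex to C9, the only carbonyl β to the hydroxyl, while the free reagent leaves the neopentyl C3 ketone alone at this temperature. With the bulky C7 pseudo-equatorial on ring B the C9 carbonyl eclipses C8–C7, pseudo-axial C5 blocks the α face, and the boron-bound hydride reaches the β face beside H8, which gives the 1,3-anti diol (O9 α, 9R).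

Step 8
Reactants: 12 4-hydroxybenzoic acid
Product: 14 4-(triisopropylsilyloxy)benzoic acid, via bis-silylated acid 13 (not isolated)
Conditions: iPr3SiCl (2.2 equiv), imidazole, DMF, rt; then AcOH–THF–H2O, rt
Reagents that add atoms: chlorotriisopropylsilane, CC(C)[Si](Cl)(C(C)C)C(C)C
Why: Exhaustive silylation and selective hydrolysis of the much more labile silyl ester give the phenol-protected acid; the hindered aryl silyl ether should outlast steps 9 to 12 and leave with fluoride.

Step 9
Reactants: 11 keto diol; 14 4-(triisopropylsilyloxy)benzoic acid
Product: 15 C9 4-(triisopropylsilyloxy)benzoate of 11 (C3 ketone; O7–H free)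
Conditions: DCC, DMAP, CH2Cl2, 0 °C to rt
Reagents that add atoms: none
Why: Steglich esterification: O9–H is the only acylable hydroxyl at this stage, because O7–H is tertiary and C3 is still a ketone, so the two secondary oxygens are told apart by timing and not by protecting groups. Should 11 rest partly as its transannular C3 hemiketal, acylation drains the open form; the C9–O bond is not broken, so 9R is retained.

Step 10
Reactants: 15 keto ester
Product: 17 C1=C2 enone with C3 ketone bearing O7 trimethylsilyl ether and C9 aryl ester, via silyl enol ether 16 (not isolated)
Conditions: Me3SiOTf (3 equiv), Et3N, CH2Cl2, 0 °C; aqueous NaHCO3 wash; then Pd(OAc)2 (1.1 equiv), MeCN, rt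
Reagents that add atoms: trimethylsilyl trifluoromethanesulfonate, C[Si](C)(C)OS(=O)(=O)C(F)(F)F
Why: Soft enolisation can only go towards C2 because C4 is quaternary, and the same reagent caps O7–H; Saegusa–Ito oxidation (palladation at C2, β-hydride elimination of H1) then gives the enone, so the place of the C1=C2 bond follows from the constitution. Both C1 epimers converge here, since palladium can take either face of the enol ether to find H1 syn.

Step 11
Reactants: 17 enone
Product: 18 allylic alcohol (O3–H α = 3S; O7 trimethylsilyl ether; C9 aryl ester)
Conditions: NaBH4, CeCl3·7H2O, MeOH, −78 to −40 °C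
Reagents that add atoms: none
Why: Luche reduction, selective for 1,2-addition and mild enough for the aryl ester and the aryl silyl ether. In the conformer with C7 pseudo-equatorial, C5 stands pseudo-axial on the α face and antiperiplanar to the incoming hydride, the C4 methyl group lies near the carbonyl plane and only H8 is 1,3-related on the β face, so β attack should give the pseudo-equatorial O3 α alcohol (3S).

Step 12
Reactants: 18 allylic alcohol; 19 3-methylbutanoyl chloride
Product: 20 fully protected diester (C3 isovalerate; C9 4-(triisopropylsilyloxy)benzoate; O7 trimethylsilyl ether)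
Conditions: pyridine, DMAP (cat.), CH2Cl2, 0 °C to rt
Reagents that add atoms: none
Why: DMAP-catalysed acylation under basic, non-ionising conditions takes place at oxygen, so that C3 keeps its configuration and no allylic shift can occur; O7 is masked and no other hydroxyl is free.

Step 13
Reactants: 20 protected diester
Product: 21 target CNP0086724.3 (3S,4R,7S,8S,9R in the labels used here)
Conditions: Bu4NF, AcOH (1:1), THF, 0 °C
Reagents that add atoms: none
Why: Fluoride removes the aryl triisopropylsilyl and the tertiary trimethylsilyl ether in one operation; acetic acid buffers the phenoxide and alkoxide so that neither ester should migrate or hydrolyse and the allylic ester is not ionised.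

## Compound list

1 | dimethyl 3-methylpentanedioate | COC(=O)CC(C)CC(=O)OC | starting material
2 | 4-methyl-1,2-bis(trimethylsilyloxy)cyclopent-1-ene | CC1CC(O[Si](C)(C)C)=C(O[Si](C)(C)C)C1 | intermediate
3 | 3-methylcyclopent-2-en-1-one | CC1=CC(=O)CC1 | starting material
4 | cis-anti-cis tricyclic ketone (photoadduct) | C[C@@H]1C[C@@]3(O[Si](C)(C)C)[C@]2(C)CCC(=O)[C@@H]2[C@@]3(O[Si](C)(C)C)C1 | intermediate
5 | potassium C6=C7 enolate of 4 | [K+].C[C@@H]1C[C@@]3(O[Si](C)(C)C)[C@]2(C)CC=C([O-])[C@@H]2[C@@]3(O[Si](C)(C)C)C1 | intermediate
6 | C6=C7 enol triflate | C[C@@H]1C[C@@]3(O[Si](C)(C)C)[C@]2(C)CC=C(OS(=O)(=O)C(F)(F)F)[C@@H]2[C@@]3(O[Si](C)(C)C)C1 | intermediate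
7 | C7-isopropyl C6=C7 olefin | C[C@@H]1C[C@@]3(O[Si](C)(C)C)[C@]2(C)CC=C(C(C)C)[C@@H]2[C@@]3(O[Si](C)(C)C)C1 | intermediate
8 | tricyclic tertiary alcohol (O7–H β) | C[C@@H]1C[C@@]3(O[Si](C)(C)C)[C@]2(C)CC[C@](O)(C(C)C)[C@@H]2[C@@]3(O[Si](C)(C)C)C1 | intermediate
9 | tricyclic triol | C[C@@H]1C[C@@]3(O)[C@]2(C)CC[C@](O)(C(C)C)[C@@H]2[C@@]3(O)C1 | intermediate
10 | cis-hydroazulene hydroxy dione | C[C@@H]1CC(=O)[C@]2(C)CC[C@](O)(C(C)C)[C@@H]2C(=O)C1 | intermediate
11 | cis-hydroazulene keto diol | C[C@@H]1CC(=O)[C@]2(C)CC[C@](O)(C(C)C)[C@@H]2[C@H](O)C1 | intermediate
12 | 4-hydroxybenzoic acid | OC(=O)c1ccc(O)cc1 | starting material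
13 | triisopropylsilyl 4-(triisopropylsilyloxy)benzoate | CC(C)[Si](C(C)C)(C(C)C)OC(=O)c1ccc(O[Si](C(C)C)(C(C)C)C(C)C)cc1 | intermediate
14 | 4-(triisopropylsilyloxy)benzoic acid | OC(=O)c1ccc(O[Si](C(C)C)(C(C)C)C(C)C)cc1 | intermediate
15 | C9 aryl ester, C3 ketone | C[C@@H]1CC(=O)[C@]2(C)CC[C@](O)(C(C)C)[C@@H]2[C@H](OC(=O)c2ccc(O[Si](C(C)C)(C(C)C)C(C)C)cc2)C1 | intermediate
16 | C2=C3 trimethylsilyl enol ether, O7 trimethylsilyl ether | C[C@@H]1C=C(O[Si](C)(C)C)[C@]2(C)CC[C@](O[Si](C)(C)C)(C(C)C)[C@@H]2[C@H](OC(=O)c2ccc(O[Si](C(C)C)(C(C)C)C(C)C)cc2)C1 | intermediate
17 | C1=C2 enone | CC1=CC(=O)[C@]2(C)CC[C@](O[Si](C)(C)C)(C(C)C)[C@@H]2[C@H](OC(=O)c2ccc(O[Si](C(C)C)(C(C)C)C(C)C)cc2)C1 | intermediate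
18 | 3S allylic alcohol | CC1=C[C@H](O)[C@]2(C)CC[C@](O[Si](C)(C)C)(C(C)C)[C@@H]2[C@H](OC(=O)c2ccc(O[Si](C(C)C)(C(C)C)C(C)C)cc2)C1 | intermediate
19 | 3-methylbutanoyl chloride | CC(C)CC(=O)Cl | starting material
20 | protected diester | CC1=C[C@H](OC(=O)CC(C)C)[C@]2(C)CC[C@](O[Si](C)(C)C)(C(C)C)[C@@H]2[C@H](OC(=O)c2ccc(O[Si](C(C)C)(C(C)C)C(C)C)cc2)C1 | intermediate
21 | CNP0086724.3 | CC1=C[C@H](OC(=O)CC(C)C)[C@]2(C)CC[C@](O)(C(C)C)[C@@H]2[C@H](OC(=O)c2ccc(O)cc2)C1 | target

## Step count and least certain steps

Total step count: 13. Longest linear sequence: 12 (steps 1 to 7 and 9 to 13).

**Step 2 (key step).**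
- Enantiofacial control may erode through excitation of unbound enone or loose binding; five-membered enones and enediol silyl ethers lie at the edge of what this catalysis has handled.
- The Lewis acid may strip the C9 silyl group, after which retro-aldol opening of C8–C9 would follow.
- The biradical may disproportionate by hydrogen transfer instead of closing between two fully substituted carbons.
- Fallback, from 2 and 3 back to 4: uncatalysed irradiation (λ above 300 nm, hexane) should give 4 together with the enantiomeric photoadduct F1. Reduction with NaBH4 in MeOH from the convex face should give the endo alcohol F2 and the enantiomeric endo alcohol F3.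
- A lipase (Candida antarctica lipase B, vinyl acetate, MTBE) should follow the usual size rule for secondary alcohols and acylate the 7R enantiomer to the acetate F4. The 7S alcohol stays unreacted and is returned to 4 by buffered Dess–Martin oxidation.

**Step 5.**
- The C7 radical is a cyclobutylcarbinyl radical, and scission of C8–C9 to an oxygen-stabilised tertiary radical may compete with O2 capture. Facial selectivity of the capture may also be incomplete.
- Fallback, from 7 back to 8, avoids radicals: buffered mCPBA epoxidation on the convex face should give the β epoxide F5, and LiEt3BH should open it at the secondary C6 to leave O7 β.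

**Step 7.**
- Ligand exchange at the tertiary hydroxyl may be slow, so that undirected reduction, epimerisation at C8 or retro-aldol cleavage gain time.
- Fallback, from 10 back to 11, uses a covalent tether. Silylation of O7–H with iPr2SiHCl and imidazole gives the diisopropylsilyl ether F6. SnCl4-catalysed intramolecular hydrosilylation of the C9 ketone gives the cyclic silylene acetal F7 (anti). HF·pyridine then releases 11.

**Step 11.**
- Ring B may react through the other conformer, which would bring hydride to the α face.
- Basic borohydride species may start loss of the C9 ester through the extended enolate.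
- Fallback, from 17 back to 18, moves the control element from the substrate to a catalyst. Corey–Bakshi–Shibata reduction with the (R)-B-methyl oxazaborolidine and catecholborane in toluene at −78 °C treats the quaternary C4 flank as the large group and should give 3S. No new compound is made.

**Step 4.**
- β-Hydride elimination and reinsertion on palladium may isomerise the isopropyl group to n-propyl or reduce the triflate.
- Fallback, from 6 back to 7, joins two sp2 carbons instead. Suzuki–Miyaura coupling with isopropenylboronic acid pinacol ester (Pd(PPh3)4, K3PO4, dioxane–H2O) gives the isopropenyl diene F8. Its unhindered 1,1-disubstituted olefin should then be hydrogenated selectively with RhCl(PPh3)3 and H2.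

## Further compounds

F1 | step 2 | enantiomer of 4 | C[C@H]1C[C@]3(O[Si](C)(C)C)[C@@]2(C)CCC(=O)[C@H]2[C@]3(O[Si](C)(C)C)C1
F2 | step 2 | endo (O7 α, 7S) alcohol from 4 | C[C@@H]1C[C@@]3(O[Si](C)(C)C)[C@]2(C)CC[C@H](O)[C@@H]2[C@@]3(O[Si](C)(C)C)C1
F3 | step 2 | enantiomer of F2 (7R) | C[C@H]1C[C@]3(O[Si](C)(C)C)[C@@]2(C)CC[C@@H](O)[C@H]2[C@]3(O[Si](C)(C)C)C1
F4 | step 2 | acetate of F3 | C[C@H]1C[C@]3(O[Si](C)(C)C)[C@@]2(C)CC[C@@H](OC(C)=O)[C@H]2[C@]3(O[Si](C)(C)C)C1
F5 | step 5 | β C6–C7 epoxide of 7 | C[C@@H]1C[C@@]3(O[Si](C)(C)C)[C@]2(C)C[C@H]4O[C@@]4(C(C)C)[C@@H]2[C@@]3(O[Si](C)(C)C)C1
F6 | step 7 | O7 diisopropylsilyl ether of 10 | C[C@@H]1CC(=O)[C@]2(C)CC[C@](O[SiH](C(C)C)C(C)C)(C(C)C)[C@@H]2C(=O)C1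
F7 | step 7 | cyclic O7,O9-diisopropylsilylene derivative of 11 | C[C@@H]1CC(=O)[C@]2(C)CC[C@](O3)(C(C)C)[C@@H]2[C@H](O[Si]3(C(C)C)C(C)C)C1
F0 | step 11 | none | none
F8 | step 4 | C7-isopropenyl C6=C7 diene | C[C@@H]1C[C@@]3(O[Si](C)(C)C)[C@]2(C)CC=C(C(C)=C)[C@@H]2[C@@]3(O[Si](C)(C)C)C1
A1 | alternative 1 | metathesis precursor, diene triol | C=C[C@H](O)[C@]2(C)CC[C@](O)(C(C)C)[C@@H]2[C@H](O)CC(C)=C
A2 | alternative 1 | bicyclic triol (bis-deacyl target) | CC1=C[C@H](O)[C@]2(C)CC[C@](O)(C(C)C)[C@@H]2[C@H](O)C1
A3 | alternative 2 | (1E,3E)-1,4-bis(tert-butyldimethylsilyloxy)buta-1,3-diene | CC(C)(C)[Si](C)(C)O/C=C/C=C/O[Si](C)(C)C(C)(C)C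
A4 | alternative 2 | endo Diels–Alder adduct, cis-hydrindenone | C1=C[C@H](O[Si](C)(C)C(C)(C)C)[C@]2(C)CCC(=O)[C@@H]2[C@@H]1O[Si](C)(C)C(C)(C)C
A5 | alternative 3 | (R)-terpinen-4-ol | CC1=CC[C@@](O)(C(C)C)CC1
A6 | alternative 3 | 5-hydroxy-5-isopropyl-2-methylcyclopent-1-ene-1-carbaldehyde | CC1=C(C=O)[C@@](O)(C(C)C)CC1
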